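**Plan** (ring numbered as the cyclohexenone: C1 = C=O, C2 bears CH2CO2Me, C3 = CH, C4 = CHOH, C5 bears the chain, C6 = CH2; chain C1'–C16')
1. Retrosynthesis, first cut: C7'–C8' of the tetraprenyl chain, between the methyl-bearing sp2 C7' of the C6'=C7' alkene and the sp3 C8'H2. Each trisubstituted alkene of the chain is followed by a CH2CH2 spacer, so C8' is the α-carbon of a γ,δ-unsaturated acid (geranylacetic acid) and can be generated as a primary radical by loss of CO2, while C7' is an (E)-alkenyl iodide on the ring half.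
2. Further cuts: C2–CH2CO2Me (α-iodoenone plus zinc ester enolate), O4–Si, the C1 ketal, and C5–C1' (allylation of the only enolisable carbon of a mono-ketalised cyclohexene-1,4-dione).
3. Forward: the six-membered ring is bought. A C9 iodo-dienyl bromide (from pent-3-yn-1-ol) alkylates it, then hydrogenation, silylation, chain coupling, ketal removal, α-iodination, zinc-enolate coupling and desilylation follow.
4. Stereochemistry: C4 and C5 (4R,5R, cis) both come from one Ru-diphosphine/diamine hydrogenation of the racemic alkylated ketone under dynamic kinetic resolution. 2'E comes from a syn-carbocupration, 6'E from a syn-hydrozirconation/iodination, 10'E from geranyl bromide; all are retained in the coupling.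
5. Helpers: the ethylene ketal keeps C1 masked (so C4 is the ketone that is alkylated and reduced, and no enone is present in the electrolysis) and TBS masks O4; both are removed after the coupling.

Key step: step 12

Remark: 1,4-dioxaspiro[4.5]dec-6-en-8-one (10) is taken as a catalogue compound. The hand of the Ru catalyst in step 7 is assigned by analogy with 2-alkylcyclohexanone hydrogenations and would be inverted if the first Mosher analysis of 13 required it.

**Step 1**
Reactants: 1 pent-3-yn-1-ol
Product: 2 5-bromopent-2-yne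
Conditions: CBr4, PPh3, CH2Cl2, 0 °C to rt
Reagents that add atoms: carbon tetrabromide, BrC(Br)(Br)Br
Why: Appel bromination of a primary alcohol by SN2 displacement of the oxyphosphonium group, with the internal alkyne inert.

**Step 2**
Reactants: 2 5-bromopent-2-yne; 3 methyl but-2-ynoate
Product: 5 methyl (2E)-3-methyloct-2-en-6-ynoate, via pent-3-ynylmagnesium bromide 4 (not isolated)
Conditions: Mg, THF, rt; CuBr·SMe2 (1.1 equiv), THF, −78 °C; then 3, −78 °C; sat. aq NH4Cl at −78 °C
Reagents that add atoms: none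
Why: Syn-carbocupration of the alkynoate by the organocopper reagent (conjugate addition to an ynoate) and protonation of the alkenylcopper at low temperature with retention should place the new chain cis to H, which is the 2E enoate.

**Step 3**
Reactants: 5 methyl (2E)-3-methyloct-2-en-6-ynoate
Product: 6 (2E)-3-methyloct-2-en-6-yn-1-ol
Conditions: DIBAL-H (2.3 equiv), CH2Cl2, −78 to 0 °C; Rochelle salt
Reagents that add atoms: none
Why: 1,2-Reduction of an α,β-unsaturated ester to the allylic alcohol by DIBAL-H, which leaves the alkene geometry and the alkyne untouched.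

**Step 4**
Reactants: 6 (2E)-3-methyloct-2-en-6-yn-1-ol
Product: 8 (2E,6E)-7-iodo-3-methylocta-2,6-dien-1-ol, via alkenylzirconocene alkoxide 7 (not isolated)
Conditions: Cp2Zr(H)Cl (3 equiv), THF, rt then 50 °C; I2, THF, 0 °C
Reagents that add atoms: iodine, II
Why: Hydrozirconation with the Schwartz reagent is syn and, under equilibrating conditions with excess reagent (one equivalent is consumed by the OH group), should place Zr on the less hindered methyl-bearing alkyne carbon, and iodinolysis of the C–Zr bond with retention then gives the 6E alkenyl iodide.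

**Step 5**
Reactants: 8 (2E,6E)-7-iodo-3-methylocta-2,6-dien-1-ol
Product: 9 (2E,6E)-1-bromo-7-iodo-3-methylocta-2,6-diene
Conditions: CBr4, PPh3, CH2Cl2, 0 °C
Reagents that add atoms: carbon tetrabromide, BrC(Br)(Br)Br
Why: Appel bromination of a primary allylic alcohol, which at 0 °C should proceed without allylic transposition or E/Z erosion and leaves the alkenyl iodide intact.

**Step 6**
Reactants: 10 1,4-dioxaspiro[4.5]dec-6-en-8-one; 9 (2E,6E)-1-bromo-7-iodo-3-methylocta-2,6-diene
Product: 12 rac-9-[(2E,6E)-7-iodo-3-methylocta-2,6-dien-1-yl]-1,4-dioxaspiro[4.5]dec-6-en-8-one, via lithium dienolate 11 (not isolated)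
Conditions: LDA (1.05 equiv), THF, −78 °C; then 9 (0.9 equiv), DMPU, −78 to −30 °C
Reagents that add atoms: none
Why: Kinetic deprotonation at the only enolisable carbon (C9; the γ-carbon is the quaternary ketal carbon) gives a cross-conjugated lithium dienolate that is C-alkylated by the primary allylic bromide in an SN2 enolate alkylation, the new stereocentre being formed racemic on purpose because it is corrected in step 7.

**Step 7**
Reactants: 12 rac-9-[(2E,6E)-7-iodo-3-methylocta-2,6-dien-1-yl]-1,4-dioxaspiro[4.5]dec-6-en-8-one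
Product: 13 (8R,9R)-9-[(2E,6E)-7-iodo-3-methylocta-2,6-dien-1-yl]-1,4-dioxaspiro[4.5]dec-6-en-8-ol
Conditions: RuCl2[(R)-binap][(S,S)-dpen] (1 mol %), t-BuOK (0.2 equiv), i-PrOH, H2 (4 atm), rt
Reagents that add atoms: none
Why: Noyori asymmetric hydrogenation under dynamic kinetic resolution: the outer-sphere Ru–H/N–H catalyst reduces only the C8 carbonyl, t-BuOK should epimerise C9 through the dienolate faster than the slow enantiomer is reduced, and the bulky hydride should attack the half-chair with an equatorial C9 side chain from the equatorial direction, so that the catalyst selects C9 (R) and C8 (R) is set cis to it, the catalyst hand being the mirror image of the one that gives (1R,2R)-cis-2-alkylcyclohexanols.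

**Step 8**
Reactants: 13 (8R,9R)-9-[(2E,6E)-7-iodo-3-methylocta-2,6-dien-1-yl]-1,4-dioxaspiro[4.5]dec-6-en-8-ol
Product: 14 tert-butyl{[(8R,9R)-9-[(2E,6E)-7-iodo-3-methylocta-2,6-dien-1-yl]-1,4-dioxaspiro[4.5]dec-6-en-8-yl]oxy}dimethylsilane
Conditions: TBSCl, imidazole, DMF, rt
Reagents that add atoms: tert-butyldimethylsilyl chloride, CC(C)(C)[Si](C)(C)Cl
Why: Standard silylation of a secondary allylic alcohol, which protects O4 against the zinc enolate of step 15 and against elimination in the later enone steps.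

**Step 9**
Reactants: 15 ethyl acetate; 16 geranyl bromide [(2E)-1-bromo-3,7-dimethylocta-2,6-diene]
Product: 18 ethyl (4E)-5,9-dimethyldeca-4,8-dienoate, via lithium ester enolate 17 (not isolated)
Conditions: LDA (1.1 equiv), THF, −78 °C; then 16, DMPU, −78 to −20 °C
Reagents that add atoms: none
Why: SN2 alkylation of the lithium enolate of ethyl acetate by a primary allylic bromide, which carries the E alkene of geranyl bromide over unchanged (the future 10'E).

**Step 10**
Reactants: 18 ethyl (4E)-5,9-dimethyldeca-4,8-dienoate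
Product: 19 (4E)-5,9-dimethyldeca-4,8-dienoic acid
Conditions: LiOH·H2O, THF/MeOH/H2O, rt; then 1 M HCl to pH 3
Reagents that add atoms: lithium hydroxide, [Li+].[OH-]
Why: Saponification of an unhindered ethyl ester under conditions that do not touch the trisubstituted alkenes.

**Step 11**
Reactants: 19 (4E)-5,9-dimethyldeca-4,8-dienoic acid
Product: 20 1,3-dioxoisoindolin-2-yl (4E)-5,9-dimethyldeca-4,8-dienoate
Conditions: N-hydroxyphthalimide, DIC, DMAP (cat.), CH2Cl2, rt
Reagents that add atoms: N-hydroxyphthalimide, O=C1c2ccccc2C(=O)N1O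
Why: Carbodiimide-mediated esterification gives the redox-active N-acyloxyphthalimide, which is reduced at a mild potential and then loses CO2.

**Step 12**
Reactants: 14 tert-butyl{[(8R,9R)-9-[(2E,6E)-7-iodo-3-methylocta-2,6-dien-1-yl]-1,4-dioxaspiro[4.5]dec-6-en-8-yl]oxy}dimethylsilane; 20 1,3-dioxoisoindolin-2-yl (4E)-5,9-dimethyldeca-4,8-dienoate
Product: 21 tert-butyldimethyl{[(8R,9R)-9-[(2E,6E,10E)-3,7,11,15-tetramethylhexadeca-2,6,10,14-tetraen-1-yl]-1,4-dioxaspiro[4.5]dec-6-en-8-yl]oxy}silane
Conditions: 20 (1.5 equiv), NiCl2·6H2O (20 mol %), 2,2'-bipyridine (20 mol %), AgNO3 (0.3 equiv), DMF, (+)Mg/(−)RVC, constant current, undivided cell, rt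
Reagents that add atoms: none
Why: Cathodic reduction gives low-valent Ni(bpy), which adds oxidatively into the C7'–I bond of 14 with retention of the 6'E geometry, while single-electron reduction of 20 expels phthalimide anion and CO2 to give the primary radical at the future C8'; capture of this radical by the alkenyl–Ni(II) species and reductive elimination from Ni(III) form the C7'(sp2)–C8'(sp3) bond, the Mg anode supplying the electrons. The closest known reaction type is the Ni-electrocatalytic decarboxylative alkenylation of redox-active esters on silver-nanoparticle-coated cathodes, a reductive cross-electrophile coupling that has been used to assemble head-to-tail polyene terpenoids from this same pair of fragment types. No ring is closed and no stereocentre is formed, so the only stereochemical demand is retention of the 6'E alkene, which stereoretentive oxidative addition and reductive elimination at nickel should secure. The step needs cross- over homo-coupling, which the excess of 20 and the silver-modified cathode (less direct ester reduction, no nickel black) should provide, and it needs the C8' radical to be trapped before it cyclises, which the chain secures because no alkene sits at a 5-exo or 6-exo distance (closure onto C10'=C11' is a reversible 3-exo process and closure onto C14'=C15' would need a seven-membered ring holding an E alkene). The ketal, silyl ether and trisubstituted alkenes are not reduced at the potential of the nickel cycle, which is why the enone is kept masked as its ketal here.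

**Step 13**
Reactants: 21 tert-butyldimethyl{[(8R,9R)-9-[(2E,6E,10E)-3,7,11,15-tetramethylhexadeca-2,6,10,14-tetraen-1-yl]-1,4-dioxaspiro[4.5]dec-6-en-8-yl]oxy}silane
Product: 22 (4R,5R)-4-[(tert-butyldimethylsilyl)oxy]-5-[(2E,6E,10E)-3,7,11,15-tetramethylhexadeca-2,6,10,14-tetraen-1-yl]cyclohex-2-en-1-one
Conditions: PPTS (cat.), acetone/H2O (9:1), 50 °C
Reagents that add atoms: water, O
Why: Mild acid hydrolysis of the allylic ethylene ketal through an allyl-stabilised oxocarbenium ion should release the conjugated enone while the TBS ether and the polyene survive PPTS.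

**Step 14**
Reactants: 22 (4R,5R)-4-[(tert-butyldimethylsilyl)oxy]-5-[(2E,6E,10E)-3,7,11,15-tetramethylhexadeca-2,6,10,14-tetraen-1-yl]cyclohex-2-en-1-one
Product: 23 (4R,5R)-4-[(tert-butyldimethylsilyl)oxy]-2-iodo-5-[(2E,6E,10E)-3,7,11,15-tetramethylhexadeca-2,6,10,14-tetraen-1-yl]cyclohex-2-en-1-one
Conditions: I2, pyridine/CH2Cl2 (1:1), 0 °C to rt, dark
Reagents that add atoms: iodine, II
Why: α-Iodination of an enone by conjugate addition of pyridine, iodination of the resulting enolate and elimination of pyridine, a sequence that works on 4-silyloxycyclohexenones and to which isolated trisubstituted alkenes respond only by reversible iodine complexation.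

**Step 15**
Reactants: 23 (4R,5R)-4-[(tert-butyldimethylsilyl)oxy]-2-iodo-5-[(2E,6E,10E)-3,7,11,15-tetramethylhexadeca-2,6,10,14-tetraen-1-yl]cyclohex-2-en-1-one; 24 methyl bromoacetate
Product: 26 methyl 2-[(3R,4R)-3-[(tert-butyldimethylsilyl)oxy]-6-oxo-4-[(2E,6E,10E)-3,7,11,15-tetramethylhexadeca-2,6,10,14-tetraen-1-yl]cyclohex-1-en-1-yl]acetate, via Reformatsky zinc reagent 25 (not isolated)
Conditions: 24, Zn dust (TMSCl-activated), THF, rt; then 23, Pd2(dba)3 (2.5 mol %), XPhos (10 mol %), THF, rt to 40 °C
Reagents that add atoms: none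
Why: Negishi-type cross-coupling of an alkenyl iodide with a Reformatsky zinc enolate, in which Pd(0) inserts into the activated C2–I bond, the weakly basic zinc enolate transmetalates and C–C reductive elimination installs the CH2CO2Me group without disturbing C4 or C5.

**Step 16**
Reactants: 26 methyl 2-[(3R,4R)-3-[(tert-butyldimethylsilyl)oxy]-6-oxo-4-[(2E,6E,10E)-3,7,11,15-tetramethylhexadeca-2,6,10,14-tetraen-1-yl]cyclohex-1-en-1-yl]acetate
Product: 27 methyl 2-[(3R,4R)-3-hydroxy-6-oxo-4-[(2E,6E,10E)-3,7,11,15-tetramethylhexadeca-2,6,10,14-tetraen-1-yl]cyclohex-1-en-1-yl]acetate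
Conditions: HF·pyridine, pyridine/THF, 0 °C to rt
Reagents that add atoms: none
Why: Buffered fluoride-mediated desilylation frees O4 under weakly acidic conditions that should avoid base-induced dehydration of the γ-hydroxy enone to a phenol and leave the methyl ester and polyene intact.

**Compound list**
1 | pent-3-yn-1-ol | CC#CCCO | starting material
2 | 5-bromopent-2-yne | CC#CCCBr | intermediate
3 | methyl but-2-ynoate | CC#CC(=O)OC | starting material
4 | pent-3-ynylmagnesium bromide | CC#CCC[Mg]Br | intermediate (not isolated)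
5 | methyl (2E)-3-methyloct-2-en-6-ynoate | CC#CCC/C(C)=C/C(=O)OC | intermediate
6 | (2E)-3-methyloct-2-en-6-yn-1-ol | CC#CCC/C(C)=C/CO | intermediate
7 | C7-zirconated alkenylzirconocene chloride, O-bound to a second zirconocene chloride | Cl[Zr](C1C=CC=C1)(C1C=CC=C1)OC/C=C(\C)CC/C=C(\C)[Zr](Cl)(C1C=CC=C1)C1C=CC=C1 | intermediate (not isolated)
8 | (2E,6E)-7-iodo-3-methylocta-2,6-dien-1-ol | OC/C=C(\C)CC/C=C(\C)I | intermediate
9 | (2E,6E)-1-bromo-7-iodo-3-methylocta-2,6-diene | BrC/C=C(\C)CC/C=C(\C)I | intermediate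
10 | 1,4-dioxaspiro[4.5]dec-6-en-8-one | O=C1C=CC2(CC1)OCCO2 | starting material
11 | lithium 1,4-dioxaspiro[4.5]deca-6,8-dien-8-olate | [Li+].[O-]C1=CCC2(OCCO2)C=C1 | intermediate (not isolated)
12 | rac-9-[(2E,6E)-7-iodo-3-methylocta-2,6-dien-1-yl]-1,4-dioxaspiro[4.5]dec-6-en-8-one | O=C1C=CC2(OCCO2)CC1C/C=C(\C)CC/C=C(\C)I | intermediate
13 | (8R,9R)-9-[(2E,6E)-7-iodo-3-methylocta-2,6-dien-1-yl]-1,4-dioxaspiro[4.5]dec-6-en-8-ol | C1=C[C@H](O)[C@H](C/C=C(\C)CC/C=C(\C)I)CC12OCCO2 | intermediate
14 | TBS ether of 13 | C1=C[C@H](O[Si](C)(C)C(C)(C)C)[C@H](C/C=C(\C)CC/C=C(\C)I)CC12OCCO2 | intermediate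
15 | ethyl acetate | CCOC(C)=O | starting material
16 | geranyl bromide | CC(C)=CCC/C(C)=C/CBr | starting material
17 | lithium 1-ethoxyethen-1-olate | [Li+].[O-]C(=C)OCC | intermediate (not isolated)
18 | ethyl (4E)-5,9-dimethyldeca-4,8-dienoate | CCOC(=O)CC/C=C(\C)CCC=C(C)C | intermediate
19 | (4E)-5,9-dimethyldeca-4,8-dienoic acid | OC(=O)CC/C=C(\C)CCC=C(C)C | intermediate
20 | 1,3-dioxoisoindolin-2-yl (4E)-5,9-dimethyldeca-4,8-dienoate | O=C(CC/C=C(\C)CCC=C(C)C)ON1C(=O)c2ccccc2C1=O | intermediate
21 | (8R,9R)-8-(TBS-oxy)-9-[(2E,6E,10E)-3,7,11,15-tetramethylhexadeca-2,6,10,14-tetraen-1-yl]-1,4-dioxaspiro[4.5]dec-6-ene | C1=C[C@H](O[Si](C)(C)C(C)(C)C)[C@H](C/C=C(\C)CC/C=C(\C)CC/C=C(\C)CCC=C(C)C)CC12OCCO2 | intermediate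
22 | (4R,5R)-4-(TBS-oxy)-5-[(2E,6E,10E)-3,7,11,15-tetramethylhexadeca-2,6,10,14-tetraen-1-yl]cyclohex-2-en-1-one | C1=C[C@H](O[Si](C)(C)C(C)(C)C)[C@H](C/C=C(\C)CC/C=C(\C)CC/C=C(\C)CCC=C(C)C)CC1=O | intermediate
23 | (4R,5R)-4-(TBS-oxy)-2-iodo-5-[(2E,6E,10E)-3,7,11,15-tetramethylhexadeca-2,6,10,14-tetraen-1-yl]cyclohex-2-en-1-one | IC1=C[C@H](O[Si](C)(C)C(C)(C)C)[C@H](C/C=C(\C)CC/C=C(\C)CC/C=C(\C)CCC=C(C)C)CC1=O | intermediate
24 | methyl bromoacetate | COC(=O)CBr | starting material
25 | (2-methoxy-2-oxoethyl)zinc bromide | COC(=O)C[Zn]Br | intermediate (not isolated)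
26 | methyl 2-[(3R,4R)-3-(TBS-oxy)-6-oxo-4-[(2E,6E,10E)-3,7,11,15-tetramethylhexadeca-2,6,10,14-tetraen-1-yl]cyclohex-1-en-1-yl]acetate | COC(=O)CC1=C[C@H](O[Si](C)(C)C(C)(C)C)[C@H](C/C=C(\C)CC/C=C(\C)CC/C=C(\C)CCC=C(C)C)CC1=O | intermediate
27 | methyl 2-[(3R,4R)-3-hydroxy-6-oxo-4-[(2E,6E,10E)-3,7,11,15-tetramethylhexadeca-2,6,10,14-tetraen-1-yl]cyclohex-1-en-1-yl]acetate | COC(=O)CC1=C[C@H](O)[C@H](C/C=C(\C)CC/C=C(\C)CC/C=C(\C)CCC=C(C)C)CC1=O | target

Total step count: 16. Longest linear sequence: 13 steps (steps 1–8, then 12–16).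

**Steps most likely to fail**

Step 7. Epimerisation at C9 of 12 may be too slow under the weakly basic hydrogenation conditions, so that the dynamic resolution collapses to a simple kinetic resolution, or the hydride may be delivered with poor facial control on the enone half-chair. The fallback sets out from 9 and comes back at 13, with the stereocentres set by an auxiliary and a bulky hydride instead of the catalyst. Commercial 1,4-dioxaspiro[4.5]decan-8-one is condensed with SAMP to the hydrazone F1. Its lithium aza-enolate (LDA, THF, −78 °C) is alkylated with 9 to give the (7R)-alkylated hydrazone F2; SAMP is chosen by analogy with the (R)-2-alkylcyclohexanones it furnishes, and RAMP would be used otherwise. Two-phase oxalic acid cleavage gives the (7R)-ketone F3. Kinetic enolisation away from the substituted α-carbon (LDA, −78 °C) and PhSeCl give the α'-phenylselanyl ketone F4. L-Selectride, attacking from the equatorial side, should give the cis hydroxy selenide F5. Oxidation with H2O2/pyridine and syn-elimination of the selenoxide away from the carbinol carbon then give 13.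

Step 12. Reductive homocoupling or protodeiodination of the alkenyl iodide, and direct cathodic reduction of the active ester, may outrun the nickel-mediated cross-coupling. The fallback sets out from 20 and 14 and comes back at 21, replacing the radical route by a two-electron sp2–sp3 Negishi coupling. Light-driven iododecarboxylation of 20 (LiI, cat. PPh3, blue light) gives (3E)-1-iodo-4,8-dimethylnona-3,7-diene F6. Zinc insertion (Zn dust, LiCl, THF, 40 °C) gives the alkylzinc iodide F7. This is coupled with 14 (PdCl2(dppf), THF/NMP, rt) to give 21.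

Step 15. Base-induced loss of silanol from the γ-silyloxy iodoenone with aromatisation, or slow transmetalation of the zinc enolate followed by protodeiodination, may erode the coupling. The fallback sets out from 23 and comes back at 26, bringing in the two carbons as a masked acetaldehyde. Suzuki–Miyaura coupling of 23 with (E)-2-(2-ethoxyvinyl)-4,4,5,5-tetramethyl-1,3,2-dioxaborolane (PdCl2(dppf), K3PO4, THF/H2O) gives the ethoxyvinyl enone F8. Mild acid hydrolysis (PPTS, wet acetone) gives the aldehyde F9. Pinnick oxidation (NaClO2, NaH2PO4, large excess of 2-methylbut-2-ene, t-BuOH/H2O, 0 °C) gives the acid F10. Methylation with TMSCHN2 in MeOH/toluene gives 26.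

**Further compounds**
F1 | step 7 | (S)-N-(1,4-dioxaspiro[4.5]decan-8-ylidene)-2-(methoxymethyl)pyrrolidin-1-amine | COC[C@@H]1CCCN1N=C1CCC2(CC1)OCCO2
F2 | step 7 | (S)-N-[(7R)-7-[(2E,6E)-7-iodo-3-methylocta-2,6-dien-1-yl]-1,4-dioxaspiro[4.5]decan-8-ylidene]-2-(methoxymethyl)pyrrolidin-1-amine | COC[C@@H]1CCCN1N=C1CCC2(OCCO2)C[C@H]1C/C=C(\C)CC/C=C(\C)I
F3 | step 7 | (7R)-7-[(2E,6E)-7-iodo-3-methylocta-2,6-dien-1-yl]-1,4-dioxaspiro[4.5]decan-8-one | O=C1CCC2(OCCO2)C[C@H]1C/C=C(\C)CC/C=C(\C)I
F4 | step 7 | (7R)-7-[(2E,6E)-7-iodo-3-methylocta-2,6-dien-1-yl]-9-(phenylselanyl)-1,4-dioxaspiro[4.5]decan-8-one (C9 epimers) | O=C1C([Se]c2ccccc2)CC2(OCCO2)C[C@H]1C/C=C(\C)CC/C=C(\C)I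
F5 | step 7 | (7R,8R)-7-[(2E,6E)-7-iodo-3-methylocta-2,6-dien-1-yl]-9-(phenylselanyl)-1,4-dioxaspiro[4.5]decan-8-ol (C9 epimers) | O[C@H]1C([Se]c2ccccc2)CC2(OCCO2)C[C@H]1C/C=C(\C)CC/C=C(\C)I
F6 | step 12 | (3E)-1-iodo-4,8-dimethylnona-3,7-diene | ICC/C=C(\C)CCC=C(C)C
F7 | step 12 | [(3E)-4,8-dimethylnona-3,7-dien-1-yl]zinc iodide | I[Zn]CC/C=C(\C)CCC=C(C)C
F8 | step 15 | (4R,5R)-4-(TBS-oxy)-2-[(E)-2-ethoxyethenyl]-5-[(2E,6E,10E)-3,7,11,15-tetramethylhexadeca-2,6,10,14-tetraen-1-yl]cyclohex-2-en-1-one | CCO/C=C/C1=C[C@H](O[Si](C)(C)C(C)(C)C)[C@H](C/C=C(\C)CC/C=C(\C)CC/C=C(\C)CCC=C(C)C)CC1=O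
F9 | step 15 | 2-[(3R,4R)-3-(TBS-oxy)-6-oxo-4-[(2E,6E,10E)-3,7,11,15-tetramethylhexadeca-2,6,10,14-tetraen-1-yl]cyclohex-1-en-1-yl]acetaldehyde | O=CCC1=C[C@H](O[Si](C)(C)C(C)(C)C)[C@H](C/C=C(\C)CC/C=C(\C)CC/C=C(\C)CCC=C(C)C)CC1=O
F10 | step 15 | 2-[(3R,4R)-3-(TBS-oxy)-6-oxo-4-[(2E,6E,10E)-3,7,11,15-tetramethylhexadeca-2,6,10,14-tetraen-1-yl]cyclohex-1-en-1-yl]acetic acid | OC(=O)CC1=C[C@H](O[Si](C)(C)C(C)(C)C)[C@H](C/C=C(\C)CC/C=C(\C)CC/C=C(\C)CCC=C(C)C)CC1=O
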